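**Retrosynthetic overview**

1. Pakyonol 18 comes from the macrocyclic benzil 16 by one acidic palladium hydrogenolysis, which turns the B–C bridge C(=O)–C(=O) into CH2–CH2 and frees the ring C hydroxyl from its benzyl ether.
2. The strategy rests on ring B: its ether oxygen sits para to the ring carbon that carries the B–C bridge. A carbonyl at that bridge carbon therefore activates the ring B C–F carbon, and a 1,2-dione bridge has no α-hydrogen. Ring 16 is opened at the O(ring A, ortho to OMe)–C(ring B) bond to the open-chain fluorobenzil phenol 15.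
3. Compound 15 comes from aldehyde 10 by Ohira–Bestmann alkynylation, Sonogashira coupling with 1-fluoro-4-iodobenzene 12, alkyne-to-dione oxidation and MOM removal.
4. Aldehyde 10 comes from SNAr of the A–D bibenzyl phenol 7 on 3-(benzyloxy)-4-fluorobenzaldehyde 9. Phenol 7 comes from a Wittig reaction of MOM-isovanillin 2 with the ylide of salt 4, then hydrogenation.
5. All four benzene rings are bought; the only ring formed is the 20-membered macrocycle, closed in step 11.

Key step: step 11

Assumption: [3-(benzyloxy)phenyl]methanol 3 is taken as a purchasable ring D building block. The alkene geometry of 6 and the relative configuration of the transient diol 17 do not matter, because both are erased later.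

**Route**

Step 1
Reactants: 1 isovanillin (3-hydroxy-4-methoxybenzaldehyde)
Product: 2 4-methoxy-3-(methoxymethoxy)benzaldehyde
Conditions: MOMCl, i-Pr2NEt, CH2Cl2, 0 °C to rt
Reagents that add atoms: chloromethyl methyl ether, COCCl
Why: O-alkylation of the phenol with an α-chloro ether (Williamson-type) should give a MOM acetal that withstands ylide, hydrogenation, carbonate and palladium coupling and is later removed by acid beside a benzyl ether.

Step 2
Reactants: 3 [3-(benzyloxy)phenyl]methanol
Product: 4 [3-(benzyloxy)benzyl]triphenylphosphonium bromide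
Conditions: PPh3·HBr, MeCN, reflux
Reagents that add atoms: triphenylphosphine hydrobromide, Br.c1ccc(cc1)P(c1ccccc1)c1ccccc1
Why: Benzylic alcohols are converted directly into phosphonium salts by triphenylphosphine hydrobromide (acid-promoted nucleophilic substitution of the protonated alcohol by the phosphine), and an aryl benzyl ether tolerates this weak acid.

Step 3
Reactants: 4 [3-(benzyloxy)benzyl]triphenylphosphonium bromide; 2 4-methoxy-3-(methoxymethoxy)benzaldehyde
Product: 6 4-{2-[3-(benzyloxy)phenyl]ethenyl}-1-methoxy-2-(methoxymethoxy)benzene (E/Z mixture), via phosphonium ylide 5 (not isolated)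
Conditions: KOtBu, THF, 0 °C; then 2, 0 °C to rt
Reagents that add atoms: none
Why: Wittig olefination of a semi-stabilised benzyl ylide with a non-enolisable aryl aldehyde should give the stilbene, whose geometry is irrelevant because the alkene is saturated in the next step.

Step 4
Reactants: 6 4-{2-[3-(benzyloxy)phenyl]ethenyl}-1-methoxy-2-(methoxymethoxy)benzene
Product: 7 3-{2-[4-methoxy-3-(methoxymethoxy)phenyl]ethyl}phenol
Conditions: H2 (1 atm), 10% Pd/C, EtOAc/EtOH, rt
Reagents that add atoms: none
Why: Heterogeneous catalytic hydrogenation should saturate the stilbene and hydrogenolyse the ring D benzyl ether in one operation, while the MOM acetal is inert under neutral conditions, so only the ring D hydroxyl is set free.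

Step 5
Reactants: 8 4-fluoro-3-hydroxybenzaldehyde
Product: 9 3-(benzyloxy)-4-fluorobenzaldehyde
Conditions: BnBr, K2CO3, DMF, rt
Reagents that add atoms: benzyl bromide, BrCc1ccccc1
Why: Williamson etherification of the phenoxide is fast at room temperature, where displacement of the aryl fluoride by the same phenoxide does not compete.

Step 6
Reactants: 7 3-{2-[4-methoxy-3-(methoxymethoxy)phenyl]ethyl}phenol; 9 3-(benzyloxy)-4-fluorobenzaldehyde
Product: 10 3-(benzyloxy)-4-(3-{2-[4-methoxy-3-(methoxymethoxy)phenyl]ethyl}phenoxy)benzaldehyde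
Conditions: K2CO3, DMF, 120 °C
Reagents that add atoms: none
Why: SNAr (addition–elimination) of the ring D phenoxide at the fluorine-bearing carbon para to the formyl group, which stabilises the Meisenheimer intermediate; 7 has a single free hydroxyl and the MOM acetal is inert to carbonate.

Step 7
Reactants: 10 3-(benzyloxy)-4-(3-{2-[4-methoxy-3-(methoxymethoxy)phenyl]ethyl}phenoxy)benzaldehyde
Product: 11 2-(benzyloxy)-4-ethynyl-1-(3-{2-[4-methoxy-3-(methoxymethoxy)phenyl]ethyl}phenoxy)benzene
Conditions: dimethyl (1-diazo-2-oxopropyl)phosphonate, K2CO3, MeOH/THF, rt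
Reagents that add atoms: dimethyl (1-diazo-2-oxopropyl)phosphonate, COP(=O)(OC)C(=[N+]=[N-])C(C)=O
Why: Seyferth–Gilbert homologation in the Ohira–Bestmann variant converts a non-enolisable aryl aldehyde into the terminal alkyne under mild carbonate conditions that leave all ethers untouched.

Step 8
Reactants: 11 2-(benzyloxy)-4-ethynyl-1-(3-{2-[4-methoxy-3-(methoxymethoxy)phenyl]ethyl}phenoxy)benzene; 12 1-fluoro-4-iodobenzene
Product: 13 2-(benzyloxy)-4-[(4-fluorophenyl)ethynyl]-1-(3-{2-[4-methoxy-3-(methoxymethoxy)phenyl]ethyl}phenoxy)benzene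
Conditions: Pd(PPh3)2Cl2 (cat.), CuI (cat.), Et3N/THF, degassed, rt to 40 °C
Reagents that add atoms: none
Why: Sonogashira coupling, in which zerovalent palladium inserts into the C–I bond only and the C–F bond is left for the later ring closure.

Step 9
Reactants: 13 2-(benzyloxy)-4-[(4-fluorophenyl)ethynyl]-1-(3-{2-[4-methoxy-3-(methoxymethoxy)phenyl]ethyl}phenoxy)benzene
Product: 14 1-[3-(benzyloxy)-4-(3-{2-[4-methoxy-3-(methoxymethoxy)phenyl]ethyl}phenoxy)phenyl]-2-(4-fluorophenyl)ethane-1,2-dione
Conditions: PdCl2 (10 mol %), DMSO, 140 °C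
Reagents that add atoms: dimethyl sulfoxide, CS(C)=O
Why: Palladium-catalysed Wacker-type oxidation of a diarylalkyne, with DMSO as oxygen donor and terminal oxidant, is a standard route to benzils and should leave the ethers, the aryl fluoride and the saturated A–D bridge alone.

Step 10
Reactants: 14 1-[3-(benzyloxy)-4-(3-{2-[4-methoxy-3-(methoxymethoxy)phenyl]ethyl}phenoxy)phenyl]-2-(4-fluorophenyl)ethane-1,2-dione
Product: 15 1-[3-(benzyloxy)-4-{3-[2-(3-hydroxy-4-methoxyphenyl)ethyl]phenoxy}phenyl]-2-(4-fluorophenyl)ethane-1,2-dione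
Conditions: 3 M aq HCl, THF, 50 °C
Reagents that add atoms: none
Why: Acid hydrolysis of the MOM acetal frees the ring A phenol, while the benzyl ether, the dione and the aryl fluoride are stable to aqueous acid.

Step 11
Reactants: 15 1-[3-(benzyloxy)-4-{3-[2-(3-hydroxy-4-methoxyphenyl)ethyl]phenoxy}phenyl]-2-(4-fluorophenyl)ethane-1,2-dione
Product: 16 macrocyclic benzil (O-benzyl pakyonol with the B–C bridge as a 1,2-dione)
Conditions: Cs2CO3, 4 Å molecular sieves, anhydrous DMF, 90 °C, slow addition of 15 to a final concentration of about 2 mM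
Reagents that add atoms: none
Why: Cs2CO3 deprotonates the ring A hydroxyl ortho to the methoxy group, and the phenoxide adds to the fluorine-bearing carbon of ring B, which lies para to a dione carbonyl; the charge of the Meisenheimer adduct is taken up by that carbonyl oxygen and loss of fluoride restores aromaticity (SNAr, addition–elimination). The closest known reactions are the carbonate-mediated phenoxide displacements on 4-fluorobenzils and 4-fluorobenzophenones used for poly(aryl ether)s, and the SNAr macro-etherifications used for cyclic diaryl ether natural products. The one ring formed is the 20-membered macrocycle, closed end to end by intramolecular O-arylation under high dilution and helped by the skewed geometry preferred by the O=C–C=O unit, which turns ring B back toward the A–D half. No stereocentre is formed. The step needs substitution at C–F in preference to oligomerisation, to lasting carbonyl addition or benzilic acid rearrangement, and to aryloxide exchange at ring C. These are secured by slow addition into a dilute suspension, by the absence of any α-hydrogen in the dione (no enolate can switch off the activation), by anhydrous carbonate (phenoxide addition to C=O is reversible, fluoride loss is not), and by fluoride being a far better nucleofuge than the ring D aryloxide.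

Step 12
Reactants: 16 macrocyclic benzil
Product: 18 pakyonol, via debenzylated macrocyclic diol 17 (not isolated)
Conditions: H2 (4 bar), 10% Pd/C, AcOH/EtOAc, HClO4 (cat.), rt to 50 °C
Reagents that add atoms: none
Why: Benzylic hydrogenolysis over palladium: the aryl ketones are reduced to benzylic alcohols, whose protonated C–O bonds (each para to an aryloxy donor) are cleaved by hydrogen to CH2, and the aryl benzyl ether is hydrogenolysed in the same operation, while methyl and diaryl ethers and the arenes are not touched.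

**Compound list**

1 | isovanillin (3-hydroxy-4-methoxybenzaldehyde) | COc1ccc(C=O)cc1O | starting material
2 | 4-methoxy-3-(methoxymethoxy)benzaldehyde | COCOc1cc(C=O)ccc1OC | intermediate
3 | [3-(benzyloxy)phenyl]methanol | OCc1cccc(OCc2ccccc2)c1 | starting material
4 | [3-(benzyloxy)benzyl]triphenylphosphonium bromide | [Br-].c1ccc(COc2cccc(C[P+](c3ccccc3)(c3ccccc3)c3ccccc3)c2)cc1 | intermediate
5 | [3-(benzyloxy)benzylidene]triphenylphosphorane (ylide, not isolated) | c1ccc(COc2cccc(C=P(c3ccccc3)(c3ccccc3)c3ccccc3)c2)cc1 | intermediate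
6 | 4-{2-[3-(benzyloxy)phenyl]ethenyl}-1-methoxy-2-(methoxymethoxy)benzene (E/Z mixture) | COCOc1cc(C=Cc2cccc(OCc3ccccc3)c2)ccc1OC | intermediate
7 | 3-{2-[4-methoxy-3-(methoxymethoxy)phenyl]ethyl}phenol (A–D bibenzyl) | COCOc1cc(CCc2cccc(O)c2)ccc1OC | intermediate
8 | 4-fluoro-3-hydroxybenzaldehyde | O=Cc1ccc(F)c(O)c1 | starting material
9 | 3-(benzyloxy)-4-fluorobenzaldehyde | O=Cc1ccc(F)c(OCc2ccccc2)c1 | intermediate
10 | 3-(benzyloxy)-4-(3-{2-[4-methoxy-3-(methoxymethoxy)phenyl]ethyl}phenoxy)benzaldehyde | COCOc1cc(CCc2cccc(Oc3ccc(C=O)cc3OCc3ccccc3)c2)ccc1OC | intermediate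
11 | 2-(benzyloxy)-4-ethynyl-1-(3-{2-[4-methoxy-3-(methoxymethoxy)phenyl]ethyl}phenoxy)benzene | COCOc1cc(CCc2cccc(Oc3ccc(C#C)cc3OCc3ccccc3)c2)ccc1OC | intermediate
12 | 1-fluoro-4-iodobenzene | Fc1ccc(I)cc1 | starting material
13 | 2-(benzyloxy)-4-[(4-fluorophenyl)ethynyl]-1-(3-{2-[4-methoxy-3-(methoxymethoxy)phenyl]ethyl}phenoxy)benzene | COCOc1cc(CCc2cccc(Oc3ccc(C#Cc4ccc(F)cc4)cc3OCc3ccccc3)c2)ccc1OC | intermediate
14 | 1-[3-(benzyloxy)-4-(3-{2-[4-methoxy-3-(methoxymethoxy)phenyl]ethyl}phenoxy)phenyl]-2-(4-fluorophenyl)ethane-1,2-dione | COCOc1cc(CCc2cccc(Oc3ccc(C(=O)C(=O)c4ccc(F)cc4)cc3OCc3ccccc3)c2)ccc1OC | intermediate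
15 | 1-[3-(benzyloxy)-4-{3-[2-(3-hydroxy-4-methoxyphenyl)ethyl]phenoxy}phenyl]-2-(4-fluorophenyl)ethane-1,2-dione (open-chain precursor) | COc1ccc(CCc2cccc(Oc3ccc(C(=O)C(=O)c4ccc(F)cc4)cc3OCc3ccccc3)c2)cc1O | intermediate
16 | macrocyclic benzil: 20-membered ring, ring C oxygen benzylated, B–C bridge as 1,2-dione | COc1ccc2cc1Oc1ccc(cc1)C(=O)C(=O)c1ccc(c(OCc3ccccc3)c1)Oc1cccc(c1)CC2 | intermediate
17 | debenzylated macrocyclic 1,2-diol at the B–C bridge (mixture of diastereomers, not isolated) | COc1ccc2cc1Oc1ccc(cc1)C(O)C(O)c1ccc(c(O)c1)Oc1cccc(c1)CC2 | intermediate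
18 | pakyonol | COc1ccc2cc1Oc1ccc(cc1)CCc1ccc(c(O)c1)Oc1cccc(c1)CC2 | target

**Step count and risks**

Total step count: 12. Longest linear sequence: 10 steps (steps 1, 3, 4, 6, 7, 8, 9, 10, 11, 12 from isovanillin).

Steps most likely to fail:

1. Step 11, SNAr macrocyclisation. Intermolecular etherification may outrun ring closure and give oligomers if the dione hinge does not bring the chain ends together. Adventitious hydroxide may also add to the dione and trigger benzilic acid rearrangement. Fallback: close the ring at the B–C bridge instead, setting out from aldehyde 10 and rejoining the route at pakyonol 18. The MOM group of 10 is removed with 3 M aq HCl in THF to give 3-(benzyloxy)-4-{3-[2-(3-hydroxy-4-methoxyphenyl)ethyl]phenoxy}benzaldehyde F1. The ring A phenoxide of F1 is arylated with 4-fluorobenzaldehyde (K2CO3, DMF, 140 °C) to give 3-(benzyloxy)-4-(3-{2-[3-(4-formylphenoxy)-4-methoxyphenyl]ethyl}phenoxy)benzaldehyde F2. Intramolecular McMurry coupling of the two formyl groups with low-valent titanium (TiCl4, Zn, pyridine, THF, reflux, slow addition) should give the macrocyclic stilbene F3, which is O-benzyl pakyonol with CH=CH in place of the B–C CH2CH2, as an E/Z mixture. Hydrogenation (H2, Pd/C, EtOAc/MeOH) saturates the alkene and cleaves the benzyl ether to give 18.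

2. Step 12, global hydrogenolysis. Deoxygenation may stall at a monoketone or alcohol stage, or acid may divert the diol stage into a pinacol-type rearrangement. Fallback: deoxygenative olefination, setting out from 16 and rejoining at 18. NaBH4 (THF/MeOH, 0 °C) reduces 16 to the O-benzyl macrocyclic 1,2-diol F4 (diastereomer mixture). 1,1'-Thiocarbonyldiimidazole (toluene, reflux) converts it into the cyclic thionocarbonate F5. Corey–Winter fragmentation with P(OMe)3 at 110 °C gives the macrocyclic stilbene F3, the same compound as in the fallback for step 11. Neutral hydrogenation (H2, Pd/C) then gives 18.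

3. Step 9, alkyne oxidation. In hot DMSO the electron-rich rings or the MOM acetal may degrade, or oxidation may go on to cleave the dione. Fallback: build the dione from the aldehyde without an alkyne, setting out from 10 and rejoining at 14. Addition of 4-fluorobenzylmagnesium chloride (THF, −78 to 0 °C) to 10 gives the racemic carbinol 1-[3-(benzyloxy)-4-(3-{2-[4-methoxy-3-(methoxymethoxy)phenyl]ethyl}phenoxy)phenyl]-2-(4-fluorophenyl)ethanol F6. Dess–Martin periodinane (CH2Cl2, rt) oxidises it to the deoxybenzoin F7. Riley oxidation of the activated methylene with SeO2 (dioxane/H2O, reflux) gives dione 14.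

**Further compounds**

F1 | step 11 | 3-(benzyloxy)-4-{3-[2-(3-hydroxy-4-methoxyphenyl)ethyl]phenoxy}benzaldehyde | COc1ccc(CCc2cccc(Oc3ccc(C=O)cc3OCc3ccccc3)c2)cc1O
F2 | step 11 | 3-(benzyloxy)-4-(3-{2-[3-(4-formylphenoxy)-4-methoxyphenyl]ethyl}phenoxy)benzaldehyde | COc1ccc(CCc2cccc(Oc3ccc(C=O)cc3OCc3ccccc3)c2)cc1Oc1ccc(C=O)cc1
F3 | step 11 | macrocyclic stilbene, O-benzyl pakyonol with CH=CH at the B–C bridge (E/Z mixture) | COc1ccc2cc1Oc1ccc(cc1)C=Cc1ccc(c(OCc3ccccc3)c1)Oc1cccc(c1)CC2
F4 | step 12 | O-benzyl macrocyclic 1,2-diol at the B–C bridge (diastereomer mixture) | COc1ccc2cc1Oc1ccc(cc1)C(O)C(O)c1ccc(c(OCc3ccccc3)c1)Oc1cccc(c1)CC2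
F5 | step 12 | cyclic thionocarbonate of diol F4 (1,3-dioxolane-2-thione fused at the B–C bridge carbons) | COc1ccc2cc1Oc1ccc(cc1)C4OC(=S)OC4c1ccc(c(OCc3ccccc3)c1)Oc1cccc(c1)CC2
F6 | step 9 | 1-[3-(benzyloxy)-4-(3-{2-[4-methoxy-3-(methoxymethoxy)phenyl]ethyl}phenoxy)phenyl]-2-(4-fluorophenyl)ethanol (racemic) | COCOc1cc(CCc2cccc(Oc3ccc(C(O)Cc4ccc(F)cc4)cc3OCc3ccccc3)c2)ccc1OC
F7 | step 9 | 1-[3-(benzyloxy)-4-(3-{2-[4-methoxy-3-(methoxymethoxy)phenyl]ethyl}phenoxy)phenyl]-2-(4-fluorophenyl)ethanone | COCOc1cc(CCc2cccc(Oc3ccc(C(=O)Cc4ccc(F)cc4)cc3OCc3ccccc3)c2)ccc1OC
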